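**Plan**

- Cuts: the Cα=Cβ enone bond (aldol condensation), the C3–C3a bond of the dihydrofuran (aryl metal onto an aldehyde), and the O1–C2 ether bond (phenoxide onto a chiral epoxide).
- Forward order: ring A is 2,4-dihydroxyacetophenone; the five-carbon side chain is attached to its 4-oxygen, ring B (the dihydrofuran) is closed next, and the cinnamoyl arm with ring C is joined last.
- Enabling feature: C3a of the benzofuran lies between the oxygen-bearing carbons C4 and C7a. It is C3 of the acetophenone, ortho to both hydroxyls, so it can be iodinated at the outset, and that iodide later becomes the C3–C3a bond.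
- Stereochemistry: C2 comes from Sharpless epoxidation of prenol and SN2 inversion in the epoxide opening; C3 is induced by C2 in the ring closure (trans); the alkene is E by thermodynamic control in the condensation.

Key step: step 9

Remark on the chemistry (assumption): the CIP descriptor of the side-chain stereocentre changes (S in 6–9, R in 10, S as C2 of 12) only because the ranking of its neighbours changes; its geometry is fixed in step 4 and not touched afterwards.

**Route**

Step 1
Reactants: 1 2,4-dihydroxyacetophenone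
Product: 2 1-(2,4-dihydroxy-3-iodophenyl)ethan-1-one
Conditions: I2, HIO3, EtOH–H2O, rt
Reagents that add atoms: iodine (II); iodic acid (O=I(=O)O)
Why: Electrophilic aromatic iodination, in which the carbon ortho to both hydroxyl groups is the most activated ring position and HIO3 re-oxidises the iodide formed so that all iodine is used.

Step 2
Reactants: 3 prenol (3-methylbut-2-en-1-ol)
Product: 4 (R)-(3,3-dimethyloxiran-2-yl)methanol
Conditions: Ti(OiPr)4 (cat.), D-(−)-diethyl tartrate (cat.), t-BuOOH, 4 Å MS, CH2Cl2, −20 °C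
Reagents that add atoms: tert-butyl hydroperoxide (CC(C)(C)OO)
Why: Sharpless asymmetric epoxidation, in which the titanium–tartrate complex binds the allylic alcohol and the hydroperoxide and delivers oxygen to one face of the alkene, which with the D-(−)-tartrate should set the (R) centre.

Step 3
Reactants: 4 (R)-(3,3-dimethyloxiran-2-yl)methanol
Product: 5 (R)-2-{[(4-methoxybenzyl)oxy]methyl}-3,3-dimethyloxirane
Conditions: NaH, 4-methoxybenzyl chloride, DMF, 0 °C → rt
Reagents that add atoms: 4-methoxybenzyl chloride (COc1ccc(CCl)cc1)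
Why: Williamson ether synthesis, in which the primary alkoxide is benzylated faster than it can undergo Payne rearrangement and the stereocentre is not involved.

Step 4
Reactants: 2 1-(2,4-dihydroxy-3-iodophenyl)ethan-1-one; 5 (R)-2-{[(4-methoxybenzyl)oxy]methyl}-3,3-dimethyloxirane
Product: 6 1-{2-hydroxy-4-[((2S)-3-hydroxy-1-[(4-methoxybenzyl)oxy]-3-methylbutan-2-yl)oxy]-3-iodophenyl}ethan-1-one
Conditions: Cs2CO3, DMF, 100 °C
Reagents that add atoms: none
Why: Base-mediated SN2 opening of an epoxide by a phenoxide, in which the more acidic, non-chelated 4-hydroxyl is deprotonated and attacks the secondary epoxide carbon (the other one is fully substituted and closed to backside attack), so the aryl ether forms with inversion and gives the (S) centre.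

Step 5
Reactants: 6 1-{2-hydroxy-4-[((2S)-3-hydroxy-1-[(4-methoxybenzyl)oxy]-3-methylbutan-2-yl)oxy]-3-iodophenyl}ethan-1-one
Product: 7 1-{4-[((2S)-3-hydroxy-1-[(4-methoxybenzyl)oxy]-3-methylbutan-2-yl)oxy]-3-iodo-2-(methoxymethoxy)phenyl}ethan-1-one
Conditions: NaH (1.05 equiv), MOMCl, DMF, 0 °C → rt
Reagents that add atoms: chloromethyl methyl ether (COCCl)
Why: Williamson-type acetal formation, in which one equivalent of NaH deprotonates only the chelated phenol and its phenoxide is alkylated by the reactive chloromethyl ether while the tertiary alcohol stays free.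

Step 6
Reactants: 7 1-{4-[((2S)-3-hydroxy-1-[(4-methoxybenzyl)oxy]-3-methylbutan-2-yl)oxy]-3-iodo-2-(methoxymethoxy)phenyl}ethan-1-one
Product: 8 1-{3-iodo-4-[((2S)-1-[(4-methoxybenzyl)oxy]-3-methyl-3-[(triethylsilyl)oxy]butan-2-yl)oxy]-2-(methoxymethoxy)phenyl}ethan-1-one
Conditions: TESOTf, 2,6-lutidine, CH2Cl2, −78 → 0 °C
Reagents that add atoms: triethylsilyl triflate (CC[Si](CC)(CC)OS(=O)(=O)C(F)(F)F)
Why: Silylation with a silyl triflate and a hindered pyridine base, which is reactive enough for a tertiary alcohol at low temperature where the ketone and the acetal are left alone.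

Step 7
Reactants: 8 1-{3-iodo-4-[((2S)-1-[(4-methoxybenzyl)oxy]-3-methyl-3-[(triethylsilyl)oxy]butan-2-yl)oxy]-2-(methoxymethoxy)phenyl}ethan-1-one
Product: 9 1-{4-[((2S)-1-hydroxy-3-methyl-3-[(triethylsilyl)oxy]butan-2-yl)oxy]-3-iodo-2-(methoxymethoxy)phenyl}ethan-1-one
Conditions: DDQ, CH2Cl2–pH 7 buffer, 0 °C → rt
Reagents that add atoms: none
Why: Oxidative cleavage of a 4-methoxybenzyl ether, in which DDQ takes hydride from the electron-rich benzylic position and water hydrolyses the oxocarbenium ion, while the silyl ether, acetal, aryl iodide and ketone are inert and the silylated tertiary hydroxyl cannot form a benzylidene acetal.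

Step 8
Reactants: 9 1-{4-[((2S)-1-hydroxy-3-methyl-3-[(triethylsilyl)oxy]butan-2-yl)oxy]-3-iodo-2-(methoxymethoxy)phenyl}ethan-1-one
Product: 10 (2R)-2-[4-acetyl-2-iodo-3-(methoxymethoxy)phenoxy]-3-methyl-3-[(triethylsilyl)oxy]butanal
Conditions: Dess–Martin periodinane, CH2Cl2, 0 °C → rt; used directly
Reagents that add atoms: none
Why: Dess–Martin oxidation of the primary alcohol under non-basic conditions, so that the alpha-aryloxy aldehyde should neither epimerise nor lose the beta-silyloxy group.

Step 9
Reactants: 10 (2R)-2-[4-acetyl-2-iodo-3-(methoxymethoxy)phenoxy]-3-methyl-3-[(triethylsilyl)oxy]butanal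
Product: 12 1-[(2S,3S)-3-hydroxy-4-(methoxymethoxy)-2-{2-[(triethylsilyl)oxy]propan-2-yl}-2,3-dihydro-1-benzofuran-5-yl]ethan-1-one, via arylchromium dichloride 11 (not isolated)
Conditions: CrCl2 (excess), NiCl2 (cat.), degassed DMF, rt; aqueous work-up
Reagents that add atoms: none
Why: CrCl2 reduces NiCl2 to zerovalent nickel, which inserts into the C–I bond and passes the aryl group on to trivalent chromium, and the arylchromium 11 adds to the tethered aldehyde to form the C3–C3a bond. The closest known reaction type is the intramolecular Nozaki–Hiyama–Kishi coupling of aryl and alkenyl iodides with aldehydes. The dihydrofuran ring (ring B) closes in the 5-exo-trig mode, the aryl carbon attacking the carbonyl carbon while the C=O bond stays outside the new ring. The new C3 stereocentre is controlled by the C2 stereocentre: the large triethylsilyloxy-isopropyl group takes the outward, pseudoequatorial place on the closing five-membered ring, the small aldehyde hydrogen lies on its side and the chromium-bound oxygen on the other, which should give the trans (2S,3S) alcohol after work-up. The step needs aldehyde-over-ketone chemoselectivity and retention of the alpha-aryloxy aldehyde configuration; the first is secured by the low basicity and aldehyde preference of organochromium reagents, the second by the neutral, base-free medium and the fast ring closure.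

Step 10
Reactants: 13 4-hydroxybenzaldehyde
Product: 14 4-(methoxymethoxy)benzaldehyde
Conditions: MOMCl, iPr2NEt, CH2Cl2, 0 °C → rt
Reagents that add atoms: chloromethyl methyl ether (COCCl)
Why: Acetal protection of a phenol by O-alkylation, giving an ether that survives hydroxide and keeps the aldehyde electrophilic, which a free 4-oxido group would not.

Step 11
Reactants: 12 1-[(2S,3S)-3-hydroxy-4-(methoxymethoxy)-2-{2-[(triethylsilyl)oxy]propan-2-yl}-2,3-dihydro-1-benzofuran-5-yl]ethan-1-one; 14 4-(methoxymethoxy)benzaldehyde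
Product: 16 (E)-1-[(2S,3S)-3-hydroxy-4-(methoxymethoxy)-2-{2-[(triethylsilyl)oxy]propan-2-yl}-2,3-dihydro-1-benzofuran-5-yl]-3-[4-(methoxymethoxy)phenyl]prop-2-en-1-one, via aldol adduct 15 (not isolated)
Conditions: KOH, EtOH, rt
Reagents that add atoms: none
Why: Claisen–Schmidt condensation, in which the enolate of the methyl ketone adds to the non-enolisable aldehyde and the aldol 15 loses water by E1cB to the conjugated enone, the E isomer forming under thermodynamic control while the acetal on O4 and the silyl ether are stable to hydroxide.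

Step 12
Reactants: 16 (E)-1-[(2S,3S)-3-hydroxy-4-(methoxymethoxy)-2-{2-[(triethylsilyl)oxy]propan-2-yl}-2,3-dihydro-1-benzofuran-5-yl]-3-[4-(methoxymethoxy)phenyl]prop-2-en-1-one
Product: 17 brosimacutin G, (E)-1-[(2S,3S)-3,4-dihydroxy-2-(2-hydroxypropan-2-yl)-2,3-dihydro-1-benzofuran-5-yl]-3-(4-hydroxyphenyl)prop-2-en-1-one
Conditions: aq. HCl (2 M), MeOH, rt
Reagents that add atoms: none
Why: Acid-catalysed hydrolysis of the two methoxymethyl acetals (the one ortho to the carbonyl being the more labile) and of the tertiary triethylsilyl ether, run dilute and at room temperature so that the C3 benzylic alcohol should not ionise and neither stereocentre is touched.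

**Compound list**

1 | 2,4-dihydroxyacetophenone | CC(=O)c1ccc(O)cc1O | starting material
2 | 1-(2,4-dihydroxy-3-iodophenyl)ethan-1-one | CC(=O)c1ccc(O)c(I)c1O | intermediate
3 | prenol (3-methylbut-2-en-1-ol) | CC(C)=CCO | starting material
4 | (R)-(3,3-dimethyloxiran-2-yl)methanol | OC[C@H]1OC1(C)C | intermediate
5 | (R)-2-{[(4-methoxybenzyl)oxy]methyl}-3,3-dimethyloxirane | COc1ccc(COC[C@H]2OC2(C)C)cc1 | intermediate
6 | 1-{2-hydroxy-4-[((2S)-3-hydroxy-1-[(4-methoxybenzyl)oxy]-3-methylbutan-2-yl)oxy]-3-iodophenyl}ethan-1-one | CC(C)(O)[C@H](COCc1ccc(OC)cc1)Oc1ccc(C(C)=O)c(O)c1I | intermediate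
7 | 1-{4-[((2S)-3-hydroxy-1-[(4-methoxybenzyl)oxy]-3-methylbutan-2-yl)oxy]-3-iodo-2-(methoxymethoxy)phenyl}ethan-1-one | CC(C)(O)[C@H](COCc1ccc(OC)cc1)Oc1ccc(C(C)=O)c(OCOC)c1I | intermediate
8 | 1-{3-iodo-4-[((2S)-1-[(4-methoxybenzyl)oxy]-3-methyl-3-[(triethylsilyl)oxy]butan-2-yl)oxy]-2-(methoxymethoxy)phenyl}ethan-1-one | CC(C)(O[Si](CC)(CC)CC)[C@H](COCc1ccc(OC)cc1)Oc1ccc(C(C)=O)c(OCOC)c1I | intermediate
9 | 1-{4-[((2S)-1-hydroxy-3-methyl-3-[(triethylsilyl)oxy]butan-2-yl)oxy]-3-iodo-2-(methoxymethoxy)phenyl}ethan-1-one | CC(C)(O[Si](CC)(CC)CC)[C@H](CO)Oc1ccc(C(C)=O)c(OCOC)c1I | intermediate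
10 | (2R)-2-[4-acetyl-2-iodo-3-(methoxymethoxy)phenoxy]-3-methyl-3-[(triethylsilyl)oxy]butanal | CC(C)(O[Si](CC)(CC)CC)[C@H](C=O)Oc1ccc(C(C)=O)c(OCOC)c1I | intermediate
11 | arylchromium dichloride derived from 10 (CrCl2 on the former C–I carbon; trivalent chromium, DMF-solvated) | CC(C)(O[Si](CC)(CC)CC)[C@H](C=O)Oc1ccc(C(C)=O)c(OCOC)c1[Cr](Cl)Cl | intermediate
12 | 1-[(2S,3S)-3-hydroxy-4-(methoxymethoxy)-2-{2-[(triethylsilyl)oxy]propan-2-yl}-2,3-dihydro-1-benzofuran-5-yl]ethan-1-one | CC(C)(O[Si](CC)(CC)CC)[C@H]1Oc2ccc(C(C)=O)c(OCOC)c2[C@@H]1O | intermediate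
13 | 4-hydroxybenzaldehyde | O=Cc1ccc(O)cc1 | starting material
14 | 4-(methoxymethoxy)benzaldehyde | COCOc1ccc(C=O)cc1 | intermediate
15 | aldol adduct, 3-hydroxy-1-[(2S,3S)-3-hydroxy-4-(methoxymethoxy)-2-{2-[(triethylsilyl)oxy]propan-2-yl}-2,3-dihydro-1-benzofuran-5-yl]-3-[4-(methoxymethoxy)phenyl]propan-1-one (both carbinol epimers) | CC(C)(O[Si](CC)(CC)CC)[C@H]1Oc2ccc(C(=O)CC(O)c3ccc(OCOC)cc3)c(OCOC)c2[C@@H]1O | intermediate
16 | (E)-1-[(2S,3S)-3-hydroxy-4-(methoxymethoxy)-2-{2-[(triethylsilyl)oxy]propan-2-yl}-2,3-dihydro-1-benzofuran-5-yl]-3-[4-(methoxymethoxy)phenyl]prop-2-en-1-one | CC(C)(O[Si](CC)(CC)CC)[C@H]1Oc2ccc(C(=O)/C=C/c3ccc(OCOC)cc3)c(OCOC)c2[C@@H]1O | intermediate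
17 | brosimacutin G, (E)-1-[(2S,3S)-3,4-dihydroxy-2-(2-hydroxypropan-2-yl)-2,3-dihydro-1-benzofuran-5-yl]-3-(4-hydroxyphenyl)prop-2-en-1-one | CC(C)(O)[C@H]1Oc2ccc(C(=O)/C=C/c3ccc(O)cc3)c(O)c2[C@@H]1O | target

**Step count and risks**

Total step count: 12. Longest linear sequence: 10 steps (3 → 17 through steps 2, 3, 4, 5, 6, 7, 8, 9, 11, 12).

Steps most likely to fail:

1. Step 4. The ortho-iodophenoxide is hindered and weakly nucleophilic, and the epoxide carbon it must attack sits next to a fully substituted centre, so the SN2 opening may be too slow and the partners may decompose at the temperature needed. Fallback, from 5 and 2, back to the route at 6: epoxide 5 is isomerised with diethylaluminium 2,2,6,6-tetramethylpiperidide in toluene at 0 °C to the allylic alcohol (S)-1-[(4-methoxybenzyl)oxy]-3-methylbut-3-en-2-ol F1, which keeps the C–O bond at the stereocentre. Mitsunobu coupling of F1 with phenol 2 (PPh3, DIAD, THF, 0 °C → rt) forms the aryl ether with inversion at the now less hindered allylic carbon and should give 1-{2-hydroxy-3-iodo-4-[((2R)-1-[(4-methoxybenzyl)oxy]-3-methylbut-3-en-2-yl)oxy]phenyl}ethan-1-one F2. Mukaiyama hydration of the 1,1-disubstituted alkene of F2 (Co(acac)2, PhSiH3, O2, THF, rt) then installs the tertiary alcohol and delivers 6.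

2. Step 9. The facial selectivity of the arylchromium addition to the aldehyde may be poor, so that the cis alcohol forms beside or in place of the trans one. Fallback, from 10, back to the route at 12: the closure is run as in step 9 and the cis product 1-[(2S,3R)-3-hydroxy-4-(methoxymethoxy)-2-{2-[(triethylsilyl)oxy]propan-2-yl}-2,3-dihydro-1-benzofuran-5-yl]ethan-1-one F3 is taken on. A Mitsunobu reaction with 4-nitrobenzoic acid (PPh3, DIAD, toluene, 0 °C → rt) inverts C3, the carboxylate entering from the ring face that carries neither the hydroxyl nor the C2 substituent, and should give (2S,3S)-5-acetyl-4-(methoxymethoxy)-2-{2-[(triethylsilyl)oxy]propan-2-yl}-2,3-dihydro-1-benzofuran-3-yl 4-nitrobenzoate F4. Methanolysis of F4 (K2CO3, MeOH, rt) should then give 12.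

3. Step 12. Under Brønsted acid the C3 benzylic alcohol, flanked by two ring oxygens, may ionise and lose water to the aromatic benzofuran, and long acid contact may cyclise the 2'-hydroxychalcone to the flavanone. Fallback, from 16, back to the route at 17: the two aryl methoxymethyl ethers are exchanged for silyl ethers without protic acid (TESOTf, 2,2'-bipyridyl, CH2Cl2, 0 °C → rt, aqueous work-up). This also silylates the C3 hydroxyl and should give (E)-1-[(2S,3S)-3,4-bis[(triethylsilyl)oxy]-2-{2-[(triethylsilyl)oxy]propan-2-yl}-2,3-dihydro-1-benzofuran-5-yl]-3-{4-[(triethylsilyl)oxy]phenyl}prop-2-en-1-one F5. All four silyl groups of F5 are then removed with a near-neutral fluoride source (Et3N·3HF, THF, rt) to give 17.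

**Further compounds**

F1 | step 4 | (S)-1-[(4-methoxybenzyl)oxy]-3-methylbut-3-en-2-ol | COc1ccc(COC[C@@H](O)C(C)=C)cc1
F2 | step 4 | 1-{2-hydroxy-3-iodo-4-[((2R)-1-[(4-methoxybenzyl)oxy]-3-methylbut-3-en-2-yl)oxy]phenyl}ethan-1-one | C=C(C)[C@H](COCc1ccc(OC)cc1)Oc1ccc(C(C)=O)c(O)c1I
F3 | step 9 | 1-[(2S,3R)-3-hydroxy-4-(methoxymethoxy)-2-{2-[(triethylsilyl)oxy]propan-2-yl}-2,3-dihydro-1-benzofuran-5-yl]ethan-1-one | CC(C)(O[Si](CC)(CC)CC)[C@H]1Oc2ccc(C(C)=O)c(OCOC)c2[C@H]1O
F4 | step 9 | (2S,3S)-5-acetyl-4-(methoxymethoxy)-2-{2-[(triethylsilyl)oxy]propan-2-yl}-2,3-dihydro-1-benzofuran-3-yl 4-nitrobenzoate | CC(C)(O[Si](CC)(CC)CC)[C@H]1Oc2ccc(C(C)=O)c(OCOC)c2[C@@H]1OC(=O)c1ccc([N+](=O)[O-])cc1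
F5 | step 12 | (E)-1-[(2S,3S)-3,4-bis[(triethylsilyl)oxy]-2-{2-[(triethylsilyl)oxy]propan-2-yl}-2,3-dihydro-1-benzofuran-5-yl]-3-{4-[(triethylsilyl)oxy]phenyl}prop-2-en-1-one | CC(C)(O[Si](CC)(CC)CC)[C@H]1Oc2ccc(C(=O)/C=C/c3ccc(O[Si](CC)(CC)CC)cc3)c(O[Si](CC)(CC)CC)c2[C@@H]1O[Si](CC)(CC)CC
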